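**Retrosynthetic overview**
1. Target 22 ⇒ aldehyde acid 21. The C7–C15 aldol bond and the lactone C6–O bond are made together in the last step, so the cyclopentane and the β-lactone close in one operation and the labile C14 centre is resolved dynamically.
2. 21 ⇒ dienyl triflate 15 plus a zinc homoenolate (C8–C17 bond); a 1,6-reduction then places the alkene at C8=C9.
3. 15 ⇒ ring C by an amine-catalysed Michael/aldol condensation of β-keto thioester 9 with enal 12 (sets C13).
4. 9 ⇒ isophorone by CBS reduction and Ireland–Claisen chirality transfer to the quaternary C10.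
5. Ring order: ring A (bought as isophorone) → ring C → cyclopentane and β-lactone together.

Assumption: ring carbons carry spongian numbers (C6 lactone carbonyl, C7, C8=C9, C10 quaternary carbon of ring A, C13, C14, C15 carbinol carbon), and the presumed biosynthesis is taken to close the cyclopentane by aldol addition of an activated C6 acyl unit (through C7) to a C15 aldehyde, the aldolate then closing the β-lactone.

**Route**

Step 1
Reactants: 1 isophorone (3,5,5-trimethylcyclohex-2-en-1-one)
Product: 3 (1R)-3,5,5-trimethylcyclohex-2-en-1-yl acetate, via (R)-isophorol 2 (not isolated)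
Conditions: (S)-2-methyl-CBS-oxazaborolidine (10 mol%), BH3·SMe2, THF, −20 °C; MeOH quench, evaporate; then Ac2O, Et3N, DMAP (cat.), CH2Cl2, rt
Reagents that add atoms: acetic anhydride, CC(=O)OC(C)=O
Why: Corey–Bakshi–Shibata reduction in which the enone C=C arm acts as the large group, so the (S)-catalyst gives the (R)-carbinol, which is acetylated in the same pot without touching the stereocentre.

Step 2
Reactants: 3 (1R)-3,5,5-trimethylcyclohex-2-en-1-yl acetate
Product: 6 2-[(1R)-1,5,5-trimethylcyclohex-2-en-1-yl]acetic acid, via silyl ketene acetal 4 (not isolated), via trimethylsilyl ester 5 (not isolated)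
Conditions: LiN(i-Pr)2, Me3SiCl, THF, −78 °C, then 65 °C; 1 M HCl work-up
Reagents that add atoms: none
Why: Ireland–Claisen [3,3] rearrangement is suprafacial on the ring, so the new C–C bond forms on the face that carried the C–O bond and the (R)-carbinol centre is traded for the (R)-quaternary centre (C10 of the target).

Step 3
Reactants: 6 2-[(1R)-1,5,5-trimethylcyclohex-2-en-1-yl]acetic acid
Product: 7 2-[(1R)-1,3,3-trimethylcyclohexyl]acetic acid
Conditions: H2 (1 atm), 10% Pd/C, EtOAc, rt
Reagents that add atoms: none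
Why: Heterogeneous hydrogenation of the only alkene (cis-disubstituted) gives saturated ring A; the quaternary centre is not involved.

Step 4
Reactants: 7 2-[(1R)-1,3,3-trimethylcyclohexyl]acetic acid
Product: 9 S-ethyl 3-oxo-4-[(1R)-1,3,3-trimethylcyclohexyl]butanethioate, via acyl Meldrum's acid 8 (not isolated)
Conditions: Meldrum's acid, DCC, DMAP, CH2Cl2, 0 °C to rt; filter; then EtSH, toluene, 80 °C
Reagents that add atoms: Meldrum's acid (2,2-dimethyl-1,3-dioxane-4,6-dione), CC1(C)OC(=O)CC(=O)O1; ethanethiol, CCS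
Why: Oikawa–Yonemitsu sequence: C-acylation of Meldrum's acid, then thermal loss of acetone and CO2 to an acylketene that the thiol traps as the β-keto thioester; no stereocentre is touched.

Step 5
Reactants: 10 prop-2-en-1-yl butanoate (allyl butanoate); 11 (2E)-but-2-enal (crotonaldehyde, 3 equiv)
Product: 12 (2E)-4-oxobut-2-en-1-yl butanoate
Conditions: second-generation Hoveyda–Grubbs catalyst, RuCl2(H2IMes)(=CH-C6H4-2-O-i-Pr) (2 mol%), CH2Cl2, 40 °C
Reagents that add atoms: none
Why: Olefin cross-metathesis between the allyl ester and crotonaldehyde gives the E-enal with loss of propene, and it already carries the butanoate of the target.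

Step 6
Reactants: 9 S-ethyl 3-oxo-4-[(1R)-1,3,3-trimethylcyclohexyl]butanethioate; 12 (2E)-4-oxobut-2-en-1-yl butanoate
Product: 14 S-ethyl (1S,6R)-6-[(butanoyloxy)methyl]-2-oxo-3-[(1R)-1,3,3-trimethylcyclohexyl]cyclohex-3-ene-1-carbothioate, via Michael adduct 13 (not isolated)
Conditions: (S)-α,α-diphenylprolinol trimethylsilyl ether (10 mol%), PhCO2H (10 mol%), toluene, 0 °C to rt; then p-TsOH·H2O (20 mol%), 60 °C
Reagents that add atoms: none
Why: Jørgensen-type iminium-catalysed Michael addition of the β-keto thioester to the E-enal, on the face away from the CPh2OSiMe3 group of the (S)-catalyst, sets C13 as R, and an acid-catalysed intramolecular aldol condensation (Robinson-type) of the hindered ketone CH2 onto the aldehyde closes ring C; the carbon between the two carbonyls stays enolisable.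

Step 7
Reactants: 14 S-ethyl (1S,6R)-6-[(butanoyloxy)methyl]-2-oxo-3-[(1R)-1,3,3-trimethylcyclohexyl]cyclohex-3-ene-1-carbothioate
Product: 15 S-ethyl (6R)-6-[(butanoyloxy)methyl]-2-[(trifluoromethanesulfonyl)oxy]-3-[(1R)-1,3,3-trimethylcyclohexyl]cyclohexa-1,3-diene-1-carbothioate
Conditions: Tf2O, i-Pr2NEt, CH2Cl2, −78 °C
Reagents that add atoms: trifluoromethanesulfonic anhydride, O=S(=O)(OS(=O)(=O)C(F)(F)F)C(F)(F)F
Why: O-sulfonylation of the β-keto thioester enolate (the only acidic site) gives the vinylogous acyl triflate regiospecifically at the C8 oxygen; C13 is untouched.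

Step 8
Reactants: 15 dienyl triflate (as above); 16 benzyl 3-bromopropanoate
Product: 18 S-ethyl (6R)-2-[3-(benzyloxy)-3-oxopropyl]-6-[(butanoyloxy)methyl]-3-[(1R)-1,3,3-trimethylcyclohexyl]cyclohexa-1,3-diene-1-carbothioate, via organozinc bromide 17 (not isolated)
Conditions: 16, Zn dust, LiCl, THF, 50 °C; then 15, Pd(PPh3)4 (5 mol%), THF, rt to 45 °C
Reagents that add atoms: none
Why: Negishi coupling of the electron-poor dienyl triflate with the zinc homoenolate puts the three-carbon acid chain on C8; the activated triflate reacts faster than the hindered conjugated thioester.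

Step 9
Reactants: 18 S-ethyl (6R)-2-[3-(benzyloxy)-3-oxopropyl]-6-[(butanoyloxy)methyl]-3-[(1R)-1,3,3-trimethylcyclohexyl]cyclohexa-1,3-diene-1-carbothioate
Product: 19 S-ethyl (1S,6R)-2-[3-(benzyloxy)-3-oxopropyl]-6-[(butanoyloxy)methyl]-3-[(1R)-1,3,3-trimethylcyclohexyl]cyclohex-2-ene-1-carbothioate (formed together with its C1 epimer)
Conditions: LiBH(s-Bu)3 (1.1 equiv), THF, −78 °C; AcOH, −78 °C
Reagents that add atoms: none
Why: 1,6-Conjugate hydride addition at the unhindered terminal CH of the dienyl thioester (the β-carbon is fully substituted) and kinetic α-protonation of the extended enolate (deconjugative protonation) leave the tetrasubstituted C8=C9 alkene; C14 forms as an epimer mixture and is fixed only in step 11.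

Step 10
Reactants: 19 S-ethyl (1S,6R)-2-[3-(benzyloxy)-3-oxopropyl]-6-[(butanoyloxy)methyl]-3-[(1R)-1,3,3-trimethylcyclohexyl]cyclohex-2-ene-1-carbothioate
Product: 21 3-[(5R,6S)-5-[(butanoyloxy)methyl]-6-formyl-2-[(1R)-1,3,3-trimethylcyclohexyl]cyclohex-1-en-1-yl]propanoic acid, via acid thioester 20 (not isolated)
Conditions: H2 (1 atm), 10% Pd/C, acetone, rt; N2 purge; then Et3SiH (3 equiv), same pot, rt
Reagents that add atoms: none
Why: Hydrogenolysis of the benzyl ester, then Fukuyama reduction of the thioester in the same pot, gives the aldehyde acid without touching the butanoate or the tetrasubstituted alkene; the C14 epimers are carried on.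

Step 11
Reactants: 21 3-[(5R,6S)-5-[(butanoyloxy)methyl]-6-formyl-2-[(1R)-1,3,3-trimethylcyclohexyl]cyclohex-1-en-1-yl]propanoic acid
Product: 22 [(2aS,7R,7aS,7bR)-2-oxo-4-[(1R)-1,3,3-trimethylcyclohexyl]-2,2a,3,5,6,7,7a,7b-octahydroindeno[1,2-b]oxet-7-yl]methyl butanoate (target; spongian numbering 7S,10R,13R,14S,15R)
Conditions: O-trimethylsilylquinidine (20 mol%), 2-bromo-1-propylpyridinium triflate (2 equiv), i-Pr2NEt (3 equiv), CH2Cl2/MeCN, rt, 48 h
Reagents that add atoms: none
Why: Proposed new method: Romo's nucleophile-catalysed aldol-lactonisation run as a dynamic kinetic resolution, in which the pyridinium salt activates the acid, the quinidine catalyst forms the acylammonium and then the C7 ammonium enolate, this adds to the C15 aldehyde and the aldolate closes the β-lactone with release of the catalyst, so that C7 and C15 are set cis by the ring and in the absolute sense given by the catalyst, anti to C13, while the C14 centre of the β,γ-unsaturated aldehyde epimerises through its dienolate under i-Pr2NEt (reprotonation at C9 is blocked by ring A) and the matched trans (14S) epimer is drained; the closest known reaction type is the catalytic asymmetric aldol-lactonisation of aldehyde acids to cyclopentane-fused β-lactones.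

**Compound list**
1 | isophorone (3,5,5-trimethylcyclohex-2-en-1-one) | CC1=CC(=O)CC(C)(C)C1 | starting material
2 | (1R)-3,5,5-trimethylcyclohex-2-en-1-ol ((R)-isophorol) | O[C@H]1C=C(C)CC(C)(C)C1 | intermediate
3 | (1R)-3,5,5-trimethylcyclohex-2-en-1-yl acetate | CC(=O)O[C@H]1C=C(C)CC(C)(C)C1 | intermediate
4 | trimethylsilyl ketene acetal of 3, trimethyl({1-[(1R)-3,5,5-trimethylcyclohex-2-en-1-yl]oxyethenyl}oxy)silane | C=C(O[Si](C)(C)C)O[C@H]1C=C(C)CC(C)(C)C1 | intermediate
5 | trimethylsilyl 2-[(1R)-1,5,5-trimethylcyclohex-2-en-1-yl]acetate | C[Si](C)(C)OC(=O)C[C@]1(C)C=CCC(C)(C)C1 | intermediate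
6 | 2-[(1R)-1,5,5-trimethylcyclohex-2-en-1-yl]acetic acid | OC(=O)C[C@]1(C)C=CCC(C)(C)C1 | intermediate
7 | 2-[(1R)-1,3,3-trimethylcyclohexyl]acetic acid | OC(=O)C[C@]1(C)CCCC(C)(C)C1 | intermediate
8 | 5-{1-hydroxy-2-[(1R)-1,3,3-trimethylcyclohexyl]ethylidene}-2,2-dimethyl-1,3-dioxane-4,6-dione | CC1(C)OC(=O)C(=C(O)C[C@]2(C)CCCC(C)(C)C2)C(=O)O1 | intermediate
9 | S-ethyl 3-oxo-4-[(1R)-1,3,3-trimethylcyclohexyl]butanethioate | CCSC(=O)CC(=O)C[C@]1(C)CCCC(C)(C)C1 | intermediate
10 | prop-2-en-1-yl butanoate (allyl butanoate) | CCCC(=O)OCC=C | starting material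
11 | (2E)-but-2-enal (crotonaldehyde) | C/C=C/C=O | starting material
12 | (2E)-4-oxobut-2-en-1-yl butanoate | CCCC(=O)OC/C=C/C=O | intermediate
13 | S-ethyl 2-[(2R)-1-(butanoyloxy)-4-oxobutan-2-yl]-3-oxo-4-[(1R)-1,3,3-trimethylcyclohexyl]butanethioate (both epimers at the carbon between the carbonyls) | CCSC(=O)C([C@H](COC(=O)CCC)CC=O)C(=O)C[C@]1(C)CCCC(C)(C)C1 | intermediate
14 | S-ethyl (1S,6R)-6-[(butanoyloxy)methyl]-2-oxo-3-[(1R)-1,3,3-trimethylcyclohexyl]cyclohex-3-ene-1-carbothioate (C1 enolisable, trans epimer drawn) | CCSC(=O)[C@@H]1C(=O)C([C@]2(C)CCCC(C)(C)C2)=CC[C@H]1COC(=O)CCC | intermediate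
15 | S-ethyl (6R)-6-[(butanoyloxy)methyl]-2-[(trifluoromethanesulfonyl)oxy]-3-[(1R)-1,3,3-trimethylcyclohexyl]cyclohexa-1,3-diene-1-carbothioate | CCSC(=O)C1=C(OS(=O)(=O)C(F)(F)F)C([C@]2(C)CCCC(C)(C)C2)=CC[C@H]1COC(=O)CCC | intermediate
16 | benzyl 3-bromopropanoate | BrCCC(=O)OCc1ccccc1 | starting material
17 | [3-(benzyloxy)-3-oxopropyl]zinc bromide | Br[Zn]CCC(=O)OCc1ccccc1 | intermediate
18 | S-ethyl (6R)-2-[3-(benzyloxy)-3-oxopropyl]-6-[(butanoyloxy)methyl]-3-[(1R)-1,3,3-trimethylcyclohexyl]cyclohexa-1,3-diene-1-carbothioate | CCSC(=O)C1=C(CCC(=O)OCc2ccccc2)C([C@]3(C)CCCC(C)(C)C3)=CC[C@H]1COC(=O)CCC | intermediate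
19 | S-ethyl (1S,6R)-2-[3-(benzyloxy)-3-oxopropyl]-6-[(butanoyloxy)methyl]-3-[(1R)-1,3,3-trimethylcyclohexyl]cyclohex-2-ene-1-carbothioate (with its C1 epimer; the 1S epimer is drawn) | CCSC(=O)[C@@H]1C(CCC(=O)OCc2ccccc2)=C([C@]3(C)CCCC(C)(C)C3)CC[C@H]1COC(=O)CCC | intermediate
20 | 3-[(5R,6S)-5-[(butanoyloxy)methyl]-6-[(ethylsulfanyl)carbonyl]-2-[(1R)-1,3,3-trimethylcyclohexyl]cyclohex-1-en-1-yl]propanoic acid (with its C6 epimer) | CCSC(=O)[C@@H]1C(CCC(=O)O)=C([C@]2(C)CCCC(C)(C)C2)CC[C@H]1COC(=O)CCC | intermediate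
21 | 3-[(5R,6S)-5-[(butanoyloxy)methyl]-6-formyl-2-[(1R)-1,3,3-trimethylcyclohexyl]cyclohex-1-en-1-yl]propanoic acid (with its C6 epimer, which interconverts) | O=C[C@@H]1C(CCC(=O)O)=C([C@]2(C)CCCC(C)(C)C2)CC[C@H]1COC(=O)CCC | intermediate
22 | [(2aS,7R,7aS,7bR)-2-oxo-4-[(1R)-1,3,3-trimethylcyclohexyl]-2,2a,3,5,6,7,7a,7b-octahydroindeno[1,2-b]oxet-7-yl]methyl butanoate | CCCC(=O)OC[C@@H]1CCC([C@]2(C)CCCC(C)(C)C2)=C2C[C@@H]3C(=O)O[C@@H]3[C@H]21 | target

**Step count and risks**
Total: 11 steps. Longest linear sequence: 10 steps (1, 2, 3, 4, 6, 7, 8, 9, 10, 11); step 5 is a one-step side branch.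

Most likely to fail, first: step 11. The dynamic resolution needs C14 to epimerise faster than the mismatched epimer cyclises, and the sense of the quinidine catalyst on this substrate is taken from the parent aldehyde acid, not from this compound. The fallback sets out from 21 and comes back at 22. It gives up the chiral amine and splits the event into a chelated thioester aldol and a separate lactonisation. Aldehyde acid 21 is converted with PhSH, DCC and DMAP into S-phenyl 3-[(5R,6S)-5-[(butanoyloxy)methyl]-6-formyl-2-[(1R)-1,3,3-trimethylcyclohexyl]cyclohex-1-en-1-yl]propanethioate F5. Soft enolisation with MgBr2·OEt2 and i-Pr2NEt in CH2Cl2 (direct thioester aldol, with C14 equilibrating under the amine) closes the cyclopentane to the cis β-hydroxy thioester S-phenyl (2S,3R,3aS,4R)-4-[(butanoyloxy)methyl]-3-hydroxy-7-[(1R)-1,3,3-trimethylcyclohexyl]-2,3,3a,4,5,6-hexahydro-1H-indene-2-carbothioate F6, which is separated from its diastereomers. LiN(SiMe3)2 in THF from −78 to 0 °C then closes the β-lactone with loss of thiophenolate (Danheiser-type) to give 22.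

Second: step 6. The ring closure asks a neopentyl-type CH2 to attack the aldehyde while the 1,3-dicarbonyl unit can divert the adduct into a lactol or 4H-pyran. The fallback sets out from 7 and comes back at 14. It removes the 1,3-dicarbonyl before ring closure and puts C15 back afterwards. Acid 7 is taken through the same acyl Meldrum's acid 8, which is opened with t-BuOH at 80 °C to tert-butyl 3-oxo-4-[(1R)-1,3,3-trimethylcyclohexyl]butanoate F1. The same amine-catalysed Michael addition to 12 gives tert-butyl 2-[(2R)-1-(butanoyloxy)-4-oxobutan-2-yl]-3-oxo-4-[(1R)-1,3,3-trimethylcyclohexyl]butanoate F2. Heating with p-TsOH in toluene at 80 °C removes the tert-butyl ester and CO2, and the resulting simple keto aldehyde can only close by the desired six-ring aldol condensation, giving [(1R)-5-oxo-4-[(1R)-1,3,3-trimethylcyclohexyl]cyclohex-3-en-1-yl]methyl butanoate F3. Kinetic enolisation of F3 at C14 with LiN(SiMe3)2 at −78 °C, capture with carbonyl sulfide and S-alkylation with EtI return β-keto thioester 14.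

Third: step 9. The bulky borohydride may attack the thioester carbonyl or be slowed by ring A next to the terminal CH. The fallback sets out from 18 and comes back at 19. It replaces hydride addition and enolate protonation by a metal-catalysed conjugate hydrosilylation with an isolable silyl dienol ether. Diene 18 with Et3SiH and RhCl(PPh3)3 (cat.) in toluene at 60 °C gives benzyl 3-[(5R)-5-[(butanoyloxy)methyl]-6-[(ethylsulfanyl)(triethylsilyloxy)methylidene]-2-[(1R)-1,3,3-trimethylcyclohexyl]cyclohex-1-en-1-yl]propanoate F4. Protodesilylation with AcOH in wet THF at 0 °C puts the proton on C14 and gives 19.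

Further compounds
F1 | step 6 | tert-butyl 3-oxo-4-[(1R)-1,3,3-trimethylcyclohexyl]butanoate | CC(C)(C)OC(=O)CC(=O)C[C@]1(C)CCCC(C)(C)C1
F2 | step 6 | tert-butyl 2-[(2R)-1-(butanoyloxy)-4-oxobutan-2-yl]-3-oxo-4-[(1R)-1,3,3-trimethylcyclohexyl]butanoate | CC(C)(C)OC(=O)C([C@H](COC(=O)CCC)CC=O)C(=O)C[C@]1(C)CCCC(C)(C)C1
F3 | step 6 | [(1R)-5-oxo-4-[(1R)-1,3,3-trimethylcyclohexyl]cyclohex-3-en-1-yl]methyl butanoate | CCCC(=O)OC[C@@H]1CC=C([C@]2(C)CCCC(C)(C)C2)C(=O)C1
F4 | step 9 | benzyl 3-[(5R)-5-[(butanoyloxy)methyl]-6-[(ethylsulfanyl)(triethylsilyloxy)methylidene]-2-[(1R)-1,3,3-trimethylcyclohexyl]cyclohex-1-en-1-yl]propanoate | CCSC(O[Si](CC)(CC)CC)=C1C(CCC(=O)OCc2ccccc2)=C([C@]3(C)CCCC(C)(C)C3)CC[C@H]1COC(=O)CCC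
F5 | step 11 | S-phenyl 3-[(5R,6S)-5-[(butanoyloxy)methyl]-6-formyl-2-[(1R)-1,3,3-trimethylcyclohexyl]cyclohex-1-en-1-yl]propanethioate | O=C[C@@H]1C(CCC(=O)Sc2ccccc2)=C([C@]3(C)CCCC(C)(C)C3)CC[C@H]1COC(=O)CCC
F6 | step 11 | S-phenyl (2S,3R,3aS,4R)-4-[(butanoyloxy)methyl]-3-hydroxy-7-[(1R)-1,3,3-trimethylcyclohexyl]-2,3,3a,4,5,6-hexahydro-1H-indene-2-carbothioate | CCCC(=O)OC[C@@H]1CCC([C@]2(C)CCCC(C)(C)C2)=C2C[C@H](C(=O)Sc3ccccc3)[C@H](O)[C@H]21
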